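Everything rests on cutting the O1–C5 bond of the oxolane ring. If the butyl chain on C5 is read as a vinyl group, this bond is an allylic ether bond, so it can be made by letting the hydroxyl on C2 (the future O1) add to the substituted end of a palladium allyl complex at C5. In one catalyst-controlled operation the key step forms that C–O bond, closes the five-membered ring and sets C5 cis to the C2 side chain; C2 itself is bought with a chiral epoxide. The precursor is an open-chain (R)-β-hydroxy ketone whose carbinol is linked by two methylene groups to an E-rich primary allylic methyl carbonate.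

Key step: step 6

Remark 1: The (S,S) antipode of the ligand is assumed to be the one that pairs with the (6R) carbinol to give the 2,5-cis oxolane, by analogy with the working model for this ligand family (oxygen nucleophile closing onto a syn allyl complex); should a trial run show the trans isomer to prevail, the (R,R) antipode takes its place in step 6 and nothing else changes.
Remark 2: Catalyst-bound species (ruthenium alkylidenes, the palladium allyl complex) are dealt with in the Why lines and carry no compound number.

Step 1
Reactants: 1 pentadecanal
Product: 2 2-tetradecyl-1,3-dithiane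
Conditions: HS(CH2)3SH, BF3·OEt2 (cat.), CH2Cl2, 0 °C → rt
Reagents that add atoms: propane-1,3-dithiol, SCCCS
Why: Lewis-acid-catalysed dithioacetalisation of an unhindered aliphatic aldehyde is reliable and turns the formyl carbon into a latent acyl anion (Corey–Seebach umpolung).

Step 2
Reactants: 2 2-tetradecyl-1,3-dithiane; 3 (R)-1,2-epoxyhex-5-ene
Product: 5 (2R)-1-(2-tetradecyl-1,3-dithian-2-yl)hex-5-en-2-ol, via 2-lithio-2-tetradecyl-1,3-dithiane 4 (not isolated)
Conditions: n-BuLi, THF, −25 °C, 2 h; then 3, −25 → 0 °C; H2O
Reagents that add atoms: none
Why: Corey–Seebach alkylation, in which the lithiated dithiane opens the monosubstituted epoxide by SN2 attack at its CH2 terminus, so the C–O bond at the stereocentre is never broken and the (R) configuration of 3 is carried unchanged into the carbinol that becomes C2 of the ring; the terminal alkene is inert.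

Step 3
Reactants: 5 (2R)-1-(2-tetradecyl-1,3-dithian-2-yl)hex-5-en-2-ol
Product: 6 (5R)-5-hydroxyhenicos-1-en-7-one
Conditions: MeI, CaCO3, MeCN/H2O (9:1), 45 °C
Reagents that add atoms: water, O
Why: S-methylation followed by hydrolysis unmasks the ketone under buffered, non-oxidising conditions that offer no halonium or mercury electrophile to the γ,δ-unsaturated alcohol (which would cyclise) and no strong acid or base to the β-hydroxy ketone (which would dehydrate or cleave by retro-aldol reaction).

Step 4
Reactants: 7 (Z)-but-2-ene-1,4-diol
Product: 8 (Z)-but-2-ene-1,4-diyl dimethyl biscarbonate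
Conditions: ClCO2Me, pyridine, CH2Cl2, 0 °C → rt
Reagents that add atoms: methyl chloroformate, COC(=O)Cl
Why: Acylation of both primary allylic hydroxyl groups with a chloroformate and pyridine is routine and leaves the alkene untouched.

Step 5
Reactants: 6 (5R)-5-hydroxyhenicos-1-en-7-one; 8 (Z)-but-2-ene-1,4-diyl dimethyl biscarbonate
Product: 9 methyl (6R)-6-hydroxy-8-oxodocos-2-en-1-yl carbonate (E-rich 2E/2Z mixture)
Conditions: second-generation Grubbs catalyst (5 mol%), 8 (3 equiv), CH2Cl2, 40 °C
Reagents that add atoms: none
Why: Olefin cross-metathesis of a terminal alkene with an excess of a symmetrical internal allylic partner tolerates the free hydroxyl and the ketone; under the equilibrating conditions of this catalyst the more stable E alkene should predominate, and no stereocentre is touched.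

Step 6
Reactants: 9 methyl (6R)-6-hydroxy-8-oxodocos-2-en-1-yl carbonate
Product: 10 1-[(2R,5S)-5-ethenyloxolan-2-yl]hexadecan-2-one
Conditions: Pd2(dba)3·CHCl3 (2.5 mol%), (S,S)-N,N'-(cyclohexane-1,2-diyl)bis[2-(diphenylphosphino)benzamide] (7.5 mol%), degassed CH2Cl2 (0.05 M), rt
Reagents that add atoms: none
Why: Zerovalent palladium carrying the C2-symmetric diphosphine ionises the primary carbonate with loss of CO2, the methoxide set free deprotonates the C6 hydroxyl (so the β-hydroxy ketone never meets an external base), and the alkoxide attacks the substituted allyl carbon of the η3-allyl complex of divalent palladium from the face opposite the metal; this is the known palladium-catalysed asymmetric allylic etherification (Tsuji–Trost cyclisation) that gives 2-vinyl oxolanes. The ring closes in a 5-exo mode, and because attack at the CH2 terminus would need a seven-membered ring holding the alkene, the two-methylene tether itself secures the branched regiochemistry. The new C5 stereocentre is set by the catalyst: the two syn complexes (palladium on either allyl face) exchange through the η1 form at the unsubstituted CH2 terminus faster than they close, and the chiral pocket of the ligand should let only one of them cyclise, placing the vinyl group cis to the C2 side chain and overriding the small bias of the existing carbinol centre. The minor 2Z isomer enters as the anti complex and must first relax to the syn series through the η1 form at the substituted carbon, which is why 9 is made under E-favouring conditions and why the risk of the route is carried here. O-alkylation is needed over C-alkylation through the ketone enolate, and the neutral medium secures it because the much less acidic α-CH2 is not deprotonated.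

Step 7
Reactants: 10 1-[(2R,5S)-5-ethenyloxolan-2-yl]hexadecan-2-one; 11 (Z)-hex-3-ene
Product: 12 1-[(2R,5S)-5-(but-1-en-1-yl)oxolan-2-yl]hexadecan-2-one (E/Z mixture)
Conditions: second-generation Grubbs catalyst (5 mol%), 11 (10 equiv), CH2Cl2, 40 °C (sealed vessel)
Reagents that add atoms: none
Why: Cross-metathesis of the monosubstituted vinyl group with a large excess of a symmetrical internal alkene transfers a propylidene unit; ketone and cyclic ether are inert to the ruthenium carbene, neither ring stereocentre is involved, and the geometry of the new alkene does not matter because it is hydrogenated next.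

Step 8
Reactants: 12 1-[(2R,5S)-5-(but-1-en-1-yl)oxolan-2-yl]hexadecan-2-one
Product: 13 1-[(2R,5R)-5-butyloxolan-2-yl]hexadecan-2-one
Conditions: H2 (1 atm), Pt/C (5 wt%), EtOAc, rt
Reagents that add atoms: none
Why: Heterogeneous hydrogenation of the disubstituted alkene; platinum is preferred to palladium because it causes little double-bond migration toward the ring oxygen (which would erase C5) and little allylic C–O hydrogenolysis, and it leaves the aliphatic ketone alone under these mild conditions, so C5 keeps its geometry and only its descriptor changes from S to R because butyl ranks below the ring CH2.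

Compound list
1 | pentadecanal | CCCCCCCCCCCCCCC=O | starting material
2 | 2-tetradecyl-1,3-dithiane | CCCCCCCCCCCCCCC1SCCCS1 | intermediate
3 | (R)-1,2-epoxyhex-5-ene, i.e. (2R)-2-(but-3-en-1-yl)oxirane | C=CCC[C@@H]1CO1 | starting material
4 | 2-lithio-2-tetradecyl-1,3-dithiane | [Li]C1(CCCCCCCCCCCCCC)SCCCS1 | intermediate (not isolated)
5 | (2R)-1-(2-tetradecyl-1,3-dithian-2-yl)hex-5-en-2-ol | CCCCCCCCCCCCCCC1(C[C@H](O)CCC=C)SCCCS1 | intermediate
6 | (5R)-5-hydroxyhenicos-1-en-7-one | CCCCCCCCCCCCCCC(=O)C[C@H](O)CCC=C | intermediate
7 | (Z)-but-2-ene-1,4-diol | OC/C=C\CO | starting material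
8 | (Z)-but-2-ene-1,4-diyl dimethyl biscarbonate | COC(=O)OC/C=C\COC(=O)OC | intermediate
9 | methyl (6R)-6-hydroxy-8-oxodocos-2-en-1-yl carbonate, E-rich 2E/2Z mixture (alkene geometry left open in the SMILES) | CCCCCCCCCCCCCCC(=O)C[C@H](O)CCC=CCOC(=O)OC | intermediate
10 | 1-[(2R,5S)-5-ethenyloxolan-2-yl]hexadecan-2-one (2,5-cis) | CCCCCCCCCCCCCCC(=O)C[C@H]1CC[C@@H](C=C)O1 | intermediate
11 | (Z)-hex-3-ene | CC/C=C\CC | starting material
12 | 1-[(2R,5S)-5-(but-1-en-1-yl)oxolan-2-yl]hexadecan-2-one, E/Z mixture (alkene geometry left open in the SMILES) | CCCCCCCCCCCCCCC(=O)C[C@H]1CC[C@@H](C=CCC)O1 | intermediate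
13 | 1-[(2R,5R)-5-butyloxolan-2-yl]hexadecan-2-one (2,5-cis) | CCCCCCCCCCCCCCC(=O)C[C@H]1CC[C@@H](CCCC)O1 | target

Total step count: 8
Longest linear sequence: 7 steps (steps 1, 2, 3, 5, 6, 7, 8, from pentadecanal); step 4 is a one-step side branch.

Steps most likely to fail

Step 6 (key step). The ligand may fail to control which allyl face the alkoxide attacks, or the anti complex from the 2Z share of 9 may close before it relaxes, so that C5 forms as a cis/trans mixture. The fallback replaces catalyst control by transfer of chirality from a purchased carbinol, and sets out from 6. Cross-metathesis of 6 with (R)-pent-1-en-3-ol (second-generation Grubbs catalyst, CH2Cl2, 40 °C) should give (3R,4E,8R)-3,8-dihydroxytetracos-4-en-10-one F1. PdCl2(MeCN)2 (5 mol%) in THF at 0 °C should then close the ring by oxypalladation of the alkene with divalent palladium and loss of the allylic hydroxyl as water. This is a net syn-SN2′ substitution that relays the C3 configuration to C5. The 3R carbinol should deliver the 5S centre and an E alkene, that is the E isomer of 12, where the fallback comes back to the route ahead of step 8.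

Step 5. Self-metathesis of 6 and stalled conversion are possible, and above all a product of mixed alkene geometry whose Z share burdens step 6. The fallback builds the allylic carbonate through an E-selective acrylate metathesis and sets out from 5, before the dithiane is removed. Cross-metathesis with methyl acrylate (second-generation Hoveyda–Grubbs catalyst, CH2Cl2, 40 °C) should give methyl (2E,6R)-6-hydroxy-7-(2-tetradecyl-1,3-dithian-2-yl)hept-2-enoate F2. Reduction with i-Bu2AlH (CH2Cl2, −78 °C) should give (2E,6R)-7-(2-tetradecyl-1,3-dithian-2-yl)hept-2-ene-1,6-diol F3. ClCO2Me and pyridine at −20 °C should acylate the primary allylic hydroxyl selectively, giving methyl (2E,6R)-6-hydroxy-7-(2-tetradecyl-1,3-dithian-2-yl)hept-2-en-1-yl carbonate F4. Removal of the dithiane as in step 3 (MeI, CaCO3, aqueous MeCN) comes back to the route at 9, now as the single 2E isomer.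

Step 7. Metathesis at the vinyl group, which is branched at the allylic ether carbon, may be slow or incomplete, with catalyst decay and self-metathesis of 10 competing. The fallback adds the two carbons by carbonyl olefination and sets out from 10. Ozonolysis (O3, CH2Cl2, −78 °C; then PPh3) should give (2S,5R)-5-(2-oxohexadecyl)oxolane-2-carbaldehyde F5. A Wittig reaction with the ylide made from propyltriphenylphosphonium bromide and NaN(SiMe3)2 (THF, −78 °C) reacts with the aldehyde far faster than with the ketone and should give the Z isomer of 12, where the fallback comes back to the route ahead of step 8.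

Further compounds
F1 | step 6 | (3R,4E,8R)-3,8-dihydroxytetracos-4-en-10-one | CCCCCCCCCCCCCCC(=O)C[C@H](O)CC/C=C/[C@H](O)CC
F2 | step 5 | methyl (2E,6R)-6-hydroxy-7-(2-tetradecyl-1,3-dithian-2-yl)hept-2-enoate | CCCCCCCCCCCCCCC1(C[C@H](O)CC/C=C/C(=O)OC)SCCCS1
F3 | step 5 | (2E,6R)-7-(2-tetradecyl-1,3-dithian-2-yl)hept-2-ene-1,6-diol | CCCCCCCCCCCCCCC1(C[C@H](O)CC/C=C/CO)SCCCS1
F4 | step 5 | methyl (2E,6R)-6-hydroxy-7-(2-tetradecyl-1,3-dithian-2-yl)hept-2-en-1-yl carbonate | CCCCCCCCCCCCCCC1(C[C@H](O)CC/C=C/COC(=O)OC)SCCCS1
F5 | step 7 | (2S,5R)-5-(2-oxohexadecyl)oxolane-2-carbaldehyde | CCCCCCCCCCCCCCC(=O)C[C@H]1CC[C@@H](C=O)O1
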